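The target is atranorin with one extra methyl group on each ring, so both aryl–methyl bonds, C5–CH3 on the benzoate ring B and C5'–CH3 on the benzoyl ring A, are disconnected together. The key step exploits the fact that C5 (ring B, para to the C2 hydroxyl) and C5' (ring A, ortho to the C4' hydroxyl) are the only hydrogen-bearing aromatic carbons of atranorin, so bromine, and then methyl, can enter nowhere else. The precursor, 5,5'-dibromoatranorin, is the intact depside with its hindered ester, aldehyde and three phenols unprotected. One twofold, base-free Stille methylation with tetramethylstannane then replaces both bromines and should give pseudocyphellarin A directly.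

Key step: step 2

Assumption: atranorin is taken as a purchasable natural depside (relay semisynthesis), and in step 2 the ring B bromide, which sits on the less electron-rich ring, is taken to couple first.

Step 1
Reactants: 1 atranorin; 2 N-bromosuccinimide
Product: 4 5,5'-dibromoatranorin, via 5'-bromoatranorin 3 (not isolated)
Conditions: NBS (2.1 equiv), DMF, 0 °C to rt, dark
Reagents that add atoms: N-bromosuccinimide, O=C1CCC(=O)N1Br
Why: Nuclear electrophilic aromatic bromination with NBS in a dipolar aprotic solvent should occur first at C5' (ortho to the C4' hydroxyl, para to the C2' hydroxyl) and then at C5 (para to the C2 hydroxyl, ortho to the depside oxygen), the only unsubstituted ring carbons, while darkness and the absence of radical initiators spare the benzylic methyl groups and the neutral medium leaves both esters and the aldehyde untouched.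

Step 2
Reactants: 4 5,5'-dibromoatranorin; 5 tetramethylstannane
Product: 7 pseudocyphellarin A, via 5'-bromo-5-methylatranorin 6 (not isolated)
Conditions: SnMe4 (6 equiv), Pd(P(t-Bu)3)2 (10 mol %), degassed NMP, 80 °C, sealed tube
Reagents that add atoms: tetramethylstannane, C[Sn](C)(C)C
Why: Each C–Br bond should add oxidatively to monoligated zerovalent palladium, a methyl group should pass from tin to the resulting divalent arylpalladium bromide, and reductive elimination should form the C5–CH3 and C5'–CH3 bonds, the cycle running once on each ring. The closest known reaction type is the Stille methylation of doubly ortho-substituted aryl bromides with SnMe4 under a bulky, electron-rich trialkylphosphine. No ring is closed and no stereocentre is created. Site selectivity is built into the substrate because bromine sits only at C5 and C5'; the selectivity that must be secured is insertion into C–Br in preference to the acyl–oxygen bond of the depside, and this follows from the much lower barrier for aryl bromides and from the shielding of an ester whose carbonyl carbon and phenolic oxygen are each flanked by two ortho substituents. Leaving out base, fluoride and protic nucleophiles protects the depside and methyl esters, the aldehyde is inert to a tetraalkylstannane, and in a dipolar aprotic solvent the three intramolecularly hydrogen-bonded phenols should be too weakly acidic to protonate P(t-Bu)3. A large excess of the volatile stannane in a sealed vessel compensates for the slow transfer of methyl from tin.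

Compound list
1 | atranorin, methyl 4-[(3-formyl-2,4-dihydroxy-6-methylbenzoyl)oxy]-2-hydroxy-3,6-dimethylbenzoate | COC(=O)c1c(C)cc(OC(=O)c2c(C)cc(O)c(C=O)c2O)c(C)c1O | starting material
2 | N-bromosuccinimide | O=C1CCC(=O)N1Br | starting material
3 | 5'-bromoatranorin, methyl 4-[(5-bromo-3-formyl-2,4-dihydroxy-6-methylbenzoyl)oxy]-2-hydroxy-3,6-dimethylbenzoate | COC(=O)c1c(C)cc(OC(=O)c2c(C)c(Br)c(O)c(C=O)c2O)c(C)c1O | intermediate
4 | 5,5'-dibromoatranorin, methyl 5-bromo-4-[(5-bromo-3-formyl-2,4-dihydroxy-6-methylbenzoyl)oxy]-2-hydroxy-3,6-dimethylbenzoate | COC(=O)c1c(C)c(Br)c(OC(=O)c2c(C)c(Br)c(O)c(C=O)c2O)c(C)c1O | intermediate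
5 | tetramethylstannane | C[Sn](C)(C)C | starting material
6 | 5'-bromo-5-methylatranorin, methyl 4-[(5-bromo-3-formyl-2,4-dihydroxy-6-methylbenzoyl)oxy]-2-hydroxy-3,5,6-trimethylbenzoate | COC(=O)c1c(C)c(C)c(OC(=O)c2c(C)c(Br)c(O)c(C=O)c2O)c(C)c1O | intermediate
7 | pseudocyphellarin A, methyl 4-[(3-formyl-2,4-dihydroxy-5,6-dimethylbenzoyl)oxy]-2-hydroxy-3,5,6-trimethylbenzoate | COC(=O)c1c(C)c(C)c(OC(=O)c2c(C)c(C)c(O)c(C=O)c2O)c(C)c1O | target

Total step count: 2
Longest linear sequence: 2 steps

Steps most likely to fail (the route has only two steps, so both are ranked, the key step first)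

Step 2. The coupling may stall after one methyl transfer or drift into hydrodebromination. Methyl transfer from tin to a doubly ortho-flanked arylpalladium bromide is slow, and the free, chelating phenols may bind palladium or quench liberated phosphine. The fallback sets out from 4. The three phenols would first be capped with N,O-bis(trimethylsilyl)acetamide (MeCN, 60 °C, then evaporation of volatiles) to give tris-O-trimethylsilyl-5,5'-dibromoatranorin F1. This aprotic substrate would undergo the Stille methylation (SnMe4, Pd(P(t-Bu)3)2, toluene, 100 °C, sealed tube) to give tris-O-trimethylsilyl-pseudocyphellarin A F2. Brief treatment with 1 M aqueous HCl in THF at room temperature would then cleave the aryl silyl ethers without touching the hindered depside, and the fallback comes back to the route at 7.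

Step 1. Ring A brominates far faster than ring B, so the second bromination may lag. The reagent would then be free to attack ring A again (ipso attack at the formyl-bearing C3', or oxidation) or to brominate benzylic methyl groups. The fallback sets out from 1. Twofold iodination with N-iodosuccinimide and catalytic CF3CO2H in MeCN/CH2Cl2 in the dark would give 5,5'-diiodoatranorin F3. This halogenation is milder and more selective, has no radical benzylic channel, and is accelerated at ring B by the acid. F3 would enter the Stille methylation of step 2 in place of 4, and the fallback comes back to the route at 7.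

Further compounds
F1 | step 2 | tris-O-trimethylsilyl-5,5'-dibromoatranorin, methyl 5-bromo-4-{[5-bromo-3-formyl-6-methyl-2,4-bis(trimethylsilyloxy)benzoyl]oxy}-3,6-dimethyl-2-(trimethylsilyloxy)benzoate | COC(=O)c1c(C)c(Br)c(OC(=O)c2c(C)c(Br)c(O[Si](C)(C)C)c(C=O)c2O[Si](C)(C)C)c(C)c1O[Si](C)(C)C
F2 | step 2 | tris-O-trimethylsilyl-pseudocyphellarin A, methyl 4-{[3-formyl-5,6-dimethyl-2,4-bis(trimethylsilyloxy)benzoyl]oxy}-3,5,6-trimethyl-2-(trimethylsilyloxy)benzoate | COC(=O)c1c(C)c(C)c(OC(=O)c2c(C)c(C)c(O[Si](C)(C)C)c(C=O)c2O[Si](C)(C)C)c(C)c1O[Si](C)(C)C
F3 | step 1 | 5,5'-diiodoatranorin, methyl 4-[(3-formyl-2,4-dihydroxy-5-iodo-6-methylbenzoyl)oxy]-2-hydroxy-5-iodo-3,6-dimethylbenzoate | COC(=O)c1c(C)c(I)c(OC(=O)c2c(C)c(I)c(O)c(C=O)c2O)c(C)c1O
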